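**Plan**

- Retrosynthesis: cut the C7–O ester bond (with 1,3-transposition of oxygen back to C9) and the C6 acetate, then the C6/C9 oxygens (singlet oxygen), then C9–C11 (B-alkyl Suzuki–Miyaura), then C1–C10 and C3–C4 of ring A in one cut, and last C10–CH3.
- Enabling feature: ring B (C5–C10), with C4 on C5 and the C8 methyl para to it, is a p-menthane and maps onto (R)-carvone. There the enolizable alpha-prime carbon C10 and the internal isopropenyl carbon C4 stand 1,3 across C5, one as enolate nucleophile and one as tertiary radical, so a C1–C3 bis-electrophile can bridge them.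
- Forward: ring B is bought as carvone; C10 is methylated; ring A is annulated in one flask with 1,3-diiodopropane ([3+3]); the C9 dienyl triflate is coupled with the C11–C15 unit; ring B is then oxygenated at C6 and acylated at C7.
- Stereochemistry: C5 from (R)-carvone; C10 from enolate alkylation anti to the isopropenyl group (hence the trans ring fusion); C6 from hydride attack anti to the axial C4 and C10 methyl groups; C7 from anti opening of a 6β,7β-acetoxonium ion; the 13E alkene from enynol 7.

Key step: step 2

Remark: positions are given in labdane numbering (ring A = C1–C5 and C10, ring B = C5–C10, side chain C11–C15, core 5S,10S), and α means the face opposite the C10 methyl group.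

**Route**

Step 1
Reactants: 1 (R)-(−)-carvone
Product: 2 (5R)-2,6-dimethyl-5-(prop-1-en-2-yl)cyclohex-2-en-1-one (6-methylcarvone, both C6 epimers)
Conditions: LiN(i-Pr)2, THF, −78 °C; MeI, −78 to 0 °C
Reagents that add atoms: iodomethane, CI
Why: Kinetic deprotonation at the alpha-prime carbon gives the cross-conjugated lithium dienolate, whose C-methylation (enolate alkylation) installs the future C10 methyl group; the C6 configuration does not matter because this centre is enolized again in step 2.

Step 2
Reactants: 2 6-methylcarvone, 3 1,3-diiodopropane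
Product: 5 (4aS,8aS)-2,5,5,8a-tetramethyl-4a,5,6,7,8,8a-hexahydronaphthalen-1(4H)-one, via alkyl iodide 4 (not isolated)
Conditions: LiN(i-Pr)2, THF, −78 °C, then added slowly to I(CH2)3I, DMPU, −78 to 0 °C; then in the same flask Fe(acac)3 (cat.), NiBr2(diglyme) (cat.), 4,4′-di-tert-butyl-2,2′-bipyridine (cat.), PhSiH3, Na2CO3, i-PrOH, 35 °C, high dilution
Reagents that add atoms: none
Why: Proposed new method: LiN(i-Pr)2 converts 2 into the cross-conjugated dienolate, which is C-alkylated at C10 by one end of 3 to give iodide 4; in the same flask an iron hydride from Fe(acac)3 and PhSiH3 transfers a hydrogen atom to the CH2 terminus of the isopropenyl group, and the tertiary C4 radical is captured by the alkylnickel species formed from the tethered primary iodide, reductive elimination forming C3–C4. The closest known reaction types are the anti-selective alkylation of 6-methylcarvone enolates and the intermolecular Markovnikov hydroalkylation of 1,1-disubstituted alkenes with primary alkyl iodides under metal-hydride hydrogen-atom-transfer/nickel dual catalysis; their union in one flask and the ring-closing variant are untested. Ring A closes in the second event as a six-membered ring by C(sp3)–C(sp3) coupling between the C4 radical and the C3 terminus of the tether, an exo-tet type closure for which no smaller or larger ring is available. C10 is set in the first event by approach of the electrophile to the enolate face opposite the C5 isopropenyl group, so the tether and C4 are trans and the ring fusion must be trans, while C4 becomes an achiral gem-dimethyl carbon because the transferred hydrogen turns the alkene CH2 into the second methyl group. The step needs mono-alkylation of 3, which slow inverse addition should secure, and hydrogen atom transfer to the electron-rich 1,1-disubstituted alkene and not to the enone, which the choice of an iron hydride over a manganese hydride should secure.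

Step 3
Reactants: 5 bicyclic enone
Product: 6 (4aS,8aS)-2,5,5,8a-tetramethyl-4a,5,6,7,8,8a-hexahydronaphthalen-1-yl trifluoromethanesulfonate
Conditions: KN(SiMe3)2, THF, −78 °C; PhNTf2, −78 to 0 °C
Reagents that add atoms: N-phenylbis(trifluoromethanesulfonimide), O=S(=O)(N(c1ccccc1)S(=O)(=O)C(F)(F)F)C(F)(F)F
Why: With no hydrogen on C10, the base removes a gamma hydrogen at C6 and the extended dienolate is O-sulfonylated (enol triflate formation), giving the ring B 6,8-diene with the leaving group on C9 and touching no stereocentre.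

Step 4
Reactants: 7 (2E)-3-methylpent-2-en-4-yn-1-ol
Product: 9 (2E)-3-methylpent-2-en-4-ynoic acid, via enynal 8 (not isolated)
Conditions: TEMPO (cat.), PhI(OAc)2, CH2Cl2, rt; then NaClO2, NaH2PO4, 2-methyl-2-butene, t-BuOH/H2O, 0 °C to rt
Reagents that add atoms: sodium chlorite, [Na+].[O-]Cl=O
Why: Nitroxyl-catalysed oxidation of the allylic alcohol to the enal followed by Pinnick oxidation should give the acid without touching the alkyne or the E geometry.

Step 5
Reactants: 9 enynoic acid
Product: 10 2-(trimethylsilyl)ethyl (2E)-3-methylpent-2-en-4-ynoate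
Conditions: Me3SiCH2CH2OH, DCC, DMAP (cat.), CH2Cl2, 0 °C to rt
Reagents that add atoms: 2-(trimethylsilyl)ethanol, C[Si](C)(C)CCO
Why: Steglich esterification masks the acid as a fluoride-labile ester that should tolerate the borane, zerovalent palladium, singlet oxygen, hydride and Lewis acid of the later steps.

Step 6
Reactants: 10 enynoate
Product: 11 2-(trimethylsilyl)ethyl (2E)-3-methylpenta-2,4-dienoate
Conditions: H2 (1 atm), Pd/CaCO3 poisoned with Pb(OAc)2, quinoline, EtOAc, rt
Reagents that add atoms: none
Why: Lindlar semihydrogenation should stop at the terminal vinyl group and keep the 2E geometry.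

Step 7
Reactants: 6 dienyl triflate, 11 dienoate
Product: 13 2-(trimethylsilyl)ethyl (13E)-labda-6,8,13-trien-15-oate, via alkylborane 12 (not isolated)
Conditions: 11, 9-BBN, THF, 0 °C to rt; then 6, Pd(dppf)Cl2 (cat.), AsPh3, Cs2CO3, DMF/H2O, rt to 50 °C
Reagents that add atoms: none
Why: Anti-Markovnikov hydroboration of the terminal vinyl group and B-alkyl Suzuki–Miyaura coupling with the hindered dienyl triflate should form C9–C11 and deliver the whole side chain with its 13E alkene.

Step 8
Reactants: 13 triene ester
Product: 15 2-(trimethylsilyl)ethyl (13E)-9α-hydroxy-6-oxolabda-7,13-dien-15-oate, via endoperoxide 14 (not isolated)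
Conditions: O2, tetraphenylporphyrin (cat.), visible light, CH2Cl2, −20 °C; then Et3N, 0 °C to rt
Reagents that add atoms: dioxygen, O=O
Why: Singlet oxygen should add to the cisoid ring B diene by [4+2] cycloaddition from the α face opposite the C10 methyl group, and Kornblum–DeLaMare rearrangement of the 6,9-endoperoxide (only C6 carries a hydrogen) should give the C6 ketone and the tertiary 9α-alcohol.

Step 9
Reactants: 15 hydroxy enone
Product: 16 2-(trimethylsilyl)ethyl (13E)-6β,9α-dihydroxylabda-7,13-dien-15-oate
Conditions: NaBH4, CeCl3·7H2O, MeOH, −40 °C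
Reagents that add atoms: none
Why: Luche 1,2-reduction should deliver hydride to the C6 carbonyl from the α face, away from the axial C4β and C10 methyl groups, which sets the axial 6β-hydroxyl.

Step 10
Reactants: 16 diol
Product: 17 2-(trimethylsilyl)ethyl (13E)-6β-acetoxy-9α-hydroxylabda-7,13-dien-15-oate
Conditions: Ac2O, Et3N, DMAP (cat.), CH2Cl2, rt
Reagents that add atoms: acetic anhydride, CC(=O)OC(C)=O
Why: Nucleophile-catalysed acylation should take place only at the secondary 6β-hydroxyl, because the tertiary C9 hydroxyl is too hindered under these conditions.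

Step 11
Reactants: 17 hydroxy acetate
Product: 18 2-(trimethylsilyl)ethyl (13E)-6β-acetoxy-7α-(3-methylbutanoyloxy)labda-8,13-dien-15-oate
Conditions: (Me2CHCH2CO)2O, Sc(OTf)3 (cat.), CH2Cl2, −20 to 0 °C
Reagents that add atoms: 3-methylbutanoic anhydride, CC(C)CC(=O)OC(=O)CC(C)C
Why: Lewis acid ionization at the tertiary allylic C9 oxygen (SN1′ allylic transposition) should give the C7–C9 allyl cation, which the axial 6β-acetate captures at C7 from the β face as a cis-fused acetoxonium ion, and isovalerate then opens this ion at the allylic C7 from the α face (trans-diaxial), setting the 7α-ester and the C8=C9 alkene while the anhydride removes the water that would give a cis-hydroxy ester.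

Step 12
Reactants: 18 silylethyl ester
Product: 19 (13E)-6β-acetoxy-7α-(3-methylbutanoyloxy)labda-8,13-dien-15-oic acid (CNP0328312.2)
Conditions: Bu4NF, AcOH, THF, 0 °C to rt
Reagents that add atoms: none
Why: Fluoride attacks silicon and the 2-(trimethylsilyl)ethyl ester fragments to ethene and the carboxylate (fluoride-induced β-elimination), which should leave the acetate, the isovalerate and every stereocentre untouched.

**Compound list**

1 | (R)-(−)-carvone | CC1=CC[C@H](CC1=O)C(C)=C | starting material
2 | (5R)-2,6-dimethyl-5-(prop-1-en-2-yl)cyclohex-2-en-1-one (both C6 epimers) | CC1=CC[C@H](C(C)C1=O)C(C)=C | intermediate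
3 | 1,3-diiodopropane | ICCCI | starting material
4 | (5S,6S)-6-(3-iodopropyl)-2,6-dimethyl-5-(prop-1-en-2-yl)cyclohex-2-en-1-one | C1C=C(C)C(=O)[C@@](C)(CCCI)[C@@H]1C(C)=C | intermediate
5 | (4aS,8aS)-2,5,5,8a-tetramethyl-4a,5,6,7,8,8a-hexahydronaphthalen-1(4H)-one | C1C=C(C)C(=O)[C@@]2(C)CCCC(C)(C)[C@H]12 | intermediate
6 | (4aS,8aS)-2,5,5,8a-tetramethyl-4a,5,6,7,8,8a-hexahydronaphthalen-1-yl trifluoromethanesulfonate | C1=CC(C)=C(OS(=O)(=O)C(F)(F)F)[C@@]2(C)CCCC(C)(C)[C@H]12 | intermediate
7 | (2E)-3-methylpent-2-en-4-yn-1-ol | C#C/C(C)=C/CO | starting material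
8 | (2E)-3-methylpent-2-en-4-ynal | C#C/C(C)=C/C=O | intermediate
9 | (2E)-3-methylpent-2-en-4-ynoic acid | C#C/C(C)=C/C(=O)O | intermediate
10 | 2-(trimethylsilyl)ethyl (2E)-3-methylpent-2-en-4-ynoate | C#C/C(C)=C/C(=O)OCC[Si](C)(C)C | intermediate
11 | 2-(trimethylsilyl)ethyl (2E)-3-methylpenta-2,4-dienoate | C=C/C(C)=C/C(=O)OCC[Si](C)(C)C | intermediate
12 | 2-(trimethylsilyl)ethyl (2E)-5-(9-borabicyclo[3.3.1]nonan-9-yl)-3-methylpent-2-enoate | C[Si](C)(C)CCOC(=O)/C=C(C)/CCB1C2CCCC1CCC2 | intermediate
13 | 2-(trimethylsilyl)ethyl (13E)-labda-6,8,13-trien-15-oate | C1=CC(C)=C(CC/C(C)=C/C(=O)OCC[Si](C)(C)C)[C@@]2(C)CCCC(C)(C)[C@H]12 | intermediate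
14 | 2-(trimethylsilyl)ethyl (13E)-6α,9α-epidioxylabda-7,13-dien-15-oate | O1O[C@H]2C=C(C)[C@]1(CC/C(C)=C/C(=O)OCC[Si](C)(C)C)[C@@]3(C)CCCC(C)(C)[C@H]23 | intermediate
15 | 2-(trimethylsilyl)ethyl (13E)-9α-hydroxy-6-oxolabda-7,13-dien-15-oate | O=C1C=C(C)[C@](O)(CC/C(C)=C/C(=O)OCC[Si](C)(C)C)[C@@]2(C)CCCC(C)(C)[C@H]12 | intermediate
16 | 2-(trimethylsilyl)ethyl (13E)-6β,9α-dihydroxylabda-7,13-dien-15-oate | O[C@@H]1C=C(C)[C@](O)(CC/C(C)=C/C(=O)OCC[Si](C)(C)C)[C@@]2(C)CCCC(C)(C)[C@H]12 | intermediate
17 | 2-(trimethylsilyl)ethyl (13E)-6β-acetoxy-9α-hydroxylabda-7,13-dien-15-oate | CC(=O)O[C@@H]1C=C(C)[C@](O)(CC/C(C)=C/C(=O)OCC[Si](C)(C)C)[C@@]2(C)CCCC(C)(C)[C@H]12 | intermediate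
18 | 2-(trimethylsilyl)ethyl (13E)-6β-acetoxy-7α-(3-methylbutanoyloxy)labda-8,13-dien-15-oate | CC(=O)O[C@@H]1[C@@H](OC(=O)CC(C)C)C(C)=C(CC/C(C)=C/C(=O)OCC[Si](C)(C)C)[C@@]2(C)CCCC(C)(C)[C@H]12 | intermediate
19 | (13E)-6β-acetoxy-7α-(3-methylbutanoyloxy)labda-8,13-dien-15-oic acid | CC(=O)O[C@@H]1[C@@H](OC(=O)CC(C)C)C(C)=C(CC/C(C)=C/C(=O)O)[C@@]2(C)CCCC(C)(C)[C@H]12 | target

**Step count and risks**

Total step count: 12. Longest linear sequence: 9 steps (steps 1–3 and 7–12 from 1; steps 4–12 from 7 are equally long).

Steps most likely to fail: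

1. Step 2. The tertiary C4 radical may be quenched by a second hydrogen atom transfer (net hydrogenation of the isopropenyl group) before nickel captures it. The iron hydride may also reduce the enone, or coupling may occur between two molecules instead of within one. The fallback sets out from 2 and returns at 5, using known chemistry only. The lithium enolate of 2 would be alkylated with ethyl 2-(bromomethyl)acrylate, again anti to the isopropenyl group, to give ethyl 2-{[(1S,6S)-1,3-dimethyl-2-oxo-6-(prop-1-en-2-yl)cyclohex-3-en-1-yl]methyl}prop-2-enoate F1. A hydrogen-atom-transfer-initiated Giese cyclization (Fe(acac)3, PhSiH3, EtOH/ethylene glycol, 60 °C), in which the C4 radical adds to the acrylate terminus, should give ethyl (4aS,8aS)-4,4,7,8a-tetramethyl-8-oxo-1,2,3,4,4a,5,8,8a-octahydronaphthalene-2-carboxylate F2. Saponification (LiOH, THF/H2O) would give (4aS,8aS)-4,4,7,8a-tetramethyl-8-oxo-1,2,3,4,4a,5,8,8a-octahydronaphthalene-2-carboxylic acid F3, and Barton reductive decarboxylation ((COCl)2; 2-mercaptopyridine N-oxide sodium salt, t-BuSH, light) would return 5.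

2. Step 7. Oxidative addition and transmetalation at the triflate carbon, flanked by a quaternary centre and a methyl-bearing alkene carbon, may be slow. Protodeboronation or β-hydride elimination of the alkylborane, or conjugate reduction of the dienoate during hydroboration, could then take over. The fallback sets out from 6 and returns at 13. Negishi coupling of 6 with the alkylzinc bromide made from 2-(2-bromoethyl)-2-methyl-1,3-dioxolane (Zn, LiCl, THF; Pd(dppf)Cl2) would give 2-methyl-2-{2-[(4aS,8aS)-2,5,5,8a-tetramethyl-4a,5,6,7,8,8a-hexahydronaphthalen-1-yl]ethyl}-1,3-dioxolane F4. Mild hydrolysis (pyridinium p-toluenesulfonate, acetone/H2O) would give 4-[(4aS,8aS)-2,5,5,8a-tetramethyl-4a,5,6,7,8,8a-hexahydronaphthalen-1-yl]butan-2-one F5. Horner–Wadsworth–Emmons olefination with 2-(trimethylsilyl)ethyl (diethoxyphosphoryl)acetate (NaH, THF) would return 13 after removal of the minor 13Z isomer.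

3. Step 11. The allyl cation may lose a proton to give trienes, traces of water may attack the central carbon of the acetoxonium ion (cis-hydroxy ester), or the two acyl groups may exchange. The fallback sets out from 17 and returns at 18. A perrhenate-catalysed 1,3-transposition of the tertiary allylic alcohol (Ph3SiOReO3 cat., Et2O, −40 to 0 °C) is suprafacial, so the 9α-hydroxyl should arrive on the α face of C7 and give 2-(trimethylsilyl)ethyl (13E)-6β-acetoxy-7α-hydroxylabda-8,13-dien-15-oate F6. Any ionized fraction would be steered to the same face by the 6β-acetate. Acylation with 3-methylbutanoyl chloride (pyridine, DMAP, CH2Cl2) would return 18.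

Further compounds
F1 | step 2 | ethyl 2-{[(1S,6S)-1,3-dimethyl-2-oxo-6-(prop-1-en-2-yl)cyclohex-3-en-1-yl]methyl}prop-2-enoate | C1C=C(C)C(=O)[C@@](C)(CC(=C)C(=O)OCC)[C@@H]1C(C)=C
F2 | step 2 | ethyl (4aS,8aS)-4,4,7,8a-tetramethyl-8-oxo-1,2,3,4,4a,5,8,8a-octahydronaphthalene-2-carboxylate (both C2 epimers) | C1C=C(C)C(=O)[C@@]2(C)CC(C(=O)OCC)CC(C)(C)[C@H]12
F3 | step 2 | (4aS,8aS)-4,4,7,8a-tetramethyl-8-oxo-1,2,3,4,4a,5,8,8a-octahydronaphthalene-2-carboxylic acid (both C2 epimers) | C1C=C(C)C(=O)[C@@]2(C)CC(C(=O)O)CC(C)(C)[C@H]12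
F4 | step 7 | 2-methyl-2-{2-[(4aS,8aS)-2,5,5,8a-tetramethyl-4a,5,6,7,8,8a-hexahydronaphthalen-1-yl]ethyl}-1,3-dioxolane | C1=CC(C)=C(CCC3(C)OCCO3)[C@@]2(C)CCCC(C)(C)[C@H]12
F5 | step 7 | 4-[(4aS,8aS)-2,5,5,8a-tetramethyl-4a,5,6,7,8,8a-hexahydronaphthalen-1-yl]butan-2-one | C1=CC(C)=C(CCC(C)=O)[C@@]2(C)CCCC(C)(C)[C@H]12
F6 | step 11 | 2-(trimethylsilyl)ethyl (13E)-6β-acetoxy-7α-hydroxylabda-8,13-dien-15-oate | CC(=O)O[C@@H]1[C@@H](O)C(C)=C(CC/C(C)=C/C(=O)OCC[Si](C)(C)C)[C@@]2(C)CCCC(C)(C)[C@H]12
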